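**Retrosynthetic overview**
1. C8–C16 (last step): a metal-hydride H-atom transfer to a macrocyclic (8E)-enone gives a C8 radical that closes across the ring onto the tetronate C2=C16 bond; one radical event turns the 11-membered ring into the cyclopentane and the cyclooctane and sets C8 and C16.
2. C12–O: face-selective epoxidation of C11=C12, then epoxide opening by the tetronate oxygen (oxabicyclo[2.2.2]octane).
3. C10–C15 and C13–C14: intramolecular Diels–Alder reaction of an (E,E,E)-trienone with a 5-methylidene tetronate (cyclohexene and 11-membered ring together).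
4. C7–C8 by Nozaki–Hiyama–Kishi coupling, C14 by Mannich methylenation, C2–C3 by opening a (3S,5R)-lactone with 3-lithio methyl tetronate; the lactone comes from 2,4-dimethylpenta-1,4-diene by cyclic hydroboration and enzymatic desymmetrisation.
5. Ring order: butenolide (bought) → cyclohexene + 11-membered carbocycle → oxabicyclooctane → cyclopentane + cyclooctane.

Assumption: atoms are numbered as in the abyssomicin family (C1 lactone carbonyl, C2 its α-carbon, C3 enol carbon, C4/C6 methyl-bearing carbons flanking C5, C7 ketone, C8–C9–C10 cyclopentane carbons, C11 carbinol, C12/C13 methyl-bearing ring carbons, C14 ring CH2, C15 lactone C–O carbon, C16 ether-bearing quaternary carbon), and the target SMILES is read as (4S,6R,8R,10S,11S,12S,13S,15S,16R).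

**Route**

Step 1
Reactants: 1 2,4-dimethylpenta-1,4-diene
Product: 3 meso-(2R,4S)-2,4-dimethylpentane-1,5-diol, via thexylborinane 2 (not isolated)
Conditions: thexylborane (made in the flask from BH3·THF and 2,3-dimethylbut-2-ene), THF, −20 → 0 °C; then NaOH, H2O2, 0 °C → rt
Reagents that add atoms: hydrogen peroxide, OO
Why: Cyclic hydroboration: the second, intramolecular B–H addition closes a six-membered borinane through a chair transition state with both methyl groups equatorial, so oxidation gives mainly the meso diol, and any dl-diol is removed as the trans-lactone after step 2.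

Step 2
Reactants: 3 meso-(2R,4S)-2,4-dimethylpentane-1,5-diol
Product: 5 (3S,5R)-3,5-dimethyltetrahydro-2H-pyran-2-one, via lactol 4 (not isolated)
Conditions: horse liver alcohol dehydrogenase (HLADH), NAD+ (cat.), FMN (cat.), air, catalase, glycine–NaOH buffer pH 9, 20 °C
Reagents that add atoms: none
Why: Enzymatic enantiotopic-group-selective oxidation: HLADH oxidises only the hydroxymethyl arm on the S carbon, the hydroxy aldehyde closes to the lactol and is oxidised again, which fixes the absolute configuration of the future C4 (S) and C6 (R).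

Step 3
Reactants: 5 (3S,5R)-3,5-dimethyltetrahydro-2H-pyran-2-one; 6 4-methoxyfuran-2(5H)-one (methyl tetronate)
Product: 9 3-[(2S,4R)-5-hydroxy-2,4-dimethylpentanoyl]-4-methoxyfuran-2(5H)-one, via 3-lithio tetronate 7 (not isolated), via lithium lactolate 8 (not isolated)
Conditions: LDA, THF, −78 °C (6 → 7); then 5, −78 °C; AcOH quench at −78 °C
Reagents that add atoms: none
Why: Kinetic vinyl lithiation of methyl tetronate at C3 and nucleophilic acyl addition to the lactone; the lithium lactolate is stable at −78 °C and opens to the ketone only on acidic quench, so the C2–C3 bond forms by single addition without epimerising C4.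

Step 4
Reactants: 9 3-[(2S,4R)-5-hydroxy-2,4-dimethylpentanoyl]-4-methoxyfuran-2(5H)-one
Product: 10 3-[(2S,4R)-2,4-dimethyl-5-oxopentanoyl]-4-methoxyfuran-2(5H)-one
Conditions: Dess–Martin periodinane, NaHCO3, CH2Cl2, 0 °C → rt
Reagents that add atoms: none
Why: Dess–Martin oxidation of the primary alcohol under buffered, non-basic conditions gives the C7 aldehyde without epimerising C6.

Step 5
Reactants: 11 (E)-2-methylbut-2-enal (tiglic aldehyde); 12 (Z)-1-bromo-2-ethoxyethene
Product: 15 (2E,4E)-4-methylhexa-2,4-dienal, via (Z)-2-ethoxyvinyllithium 13 (not isolated), via lithium alkoxide adduct 14 (not isolated)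
Conditions: n-BuLi, Et2O, −78 °C (12 → 13); then 11, −78 °C; then 1 M HCl, THF, rt
Reagents that add atoms: water, O
Why: Two-carbon formyl-olefination: Br–Li exchange with retention gives an acetaldehyde β-anion equivalent, 1,2-addition to the aldehyde and acid hydrolysis of the enol ether with allylic transposition give the thermodynamically favoured E,E-dienal.

Step 6
Reactants: 15 (2E,4E)-4-methylhexa-2,4-dienal
Product: 16 (1E,3E,5E)-1-iodo-5-methylhepta-1,3,5-triene
Conditions: CHI3, CrCl2, THF–dioxane, 0 °C, dark
Reagents that add atoms: iodoform, IC(I)I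
Why: Takai olefination: the gem-dichromium species from CHI3 and CrCl2 converts the aldehyde into the E-vinyl iodide and supplies C8.

Step 7
Reactants: 10 3-[(2S,4R)-2,4-dimethyl-5-oxopentanoyl]-4-methoxyfuran-2(5H)-one; 16 (1E,3E,5E)-1-iodo-5-methylhepta-1,3,5-triene
Product: 17 3-[(2S,4R,6E,8E,10E)-5-hydroxy-2,4,10-trimethyldodeca-6,8,10-trienoyl]-4-methoxyfuran-2(5H)-one (C5' epimers)
Conditions: CrCl2, NiCl2 (cat.), DMSO, rt
Reagents that add atoms: none
Why: Nozaki–Hiyama–Kishi coupling: the alkenyl chromium species adds to the aldehyde only, leaving the ketone and the vinylogous ester untouched, with retention of the triene geometry; the new carbinol centre is removed in step 8.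

Step 8
Reactants: 17 3-[(2S,4R,6E,8E,10E)-5-hydroxy-2,4,10-trimethyldodeca-6,8,10-trienoyl]-4-methoxyfuran-2(5H)-one
Product: 18 3-[(2S,4R,6E,8E,10E)-2,4,10-trimethyl-5-oxododeca-6,8,10-trienoyl]-4-methoxyfuran-2(5H)-one
Conditions: Dess–Martin periodinane, NaHCO3, CH2Cl2, 0 °C
Reagents that add atoms: none
Why: Dess–Martin oxidation of the dienylic alcohol gives the (E,E,E)-trienone under conditions that do not epimerise C4 or C6.

Step 9
Reactants: 18 3-[(2S,4R,6E,8E,10E)-2,4,10-trimethyl-5-oxododeca-6,8,10-trienoyl]-4-methoxyfuran-2(5H)-one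
Product: 21 4-methoxy-5-methylidene-3-[(2S,4R,6E,8E,10E)-2,4,10-trimethyl-5-oxododeca-6,8,10-trienoyl]furan-2(5H)-one, via Mannich base 19 (not isolated), via ammonium iodide 20 (not isolated)
Conditions: LiHMDS, THF, −78 °C; Eschenmoser's salt, −78 → 0 °C; then MeI, CH2Cl2, rt; aq NaHCO3
Reagents that add atoms: Eschenmoser's salt (N,N-dimethylmethyleneiminium iodide), C=[N+](C)C.[I-]
Why: Mannich methylenation: the ring CH2 of the 3-acyl tetronate is the most acidic site (its anion is an aromatic furanolate conjugated to the acyl group), so it alone is aminomethylated, and quaternisation followed by E1cB elimination gives the exocyclic alkene (C14).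

Step 10
Reactants: 21 4-methoxy-5-methylidene-3-[(2S,4R,6E,8E,10E)-2,4,10-trimethyl-5-oxododeca-6,8,10-trienoyl]furan-2(5H)-one
Product: 22 macrocyclic Diels–Alder adduct (4S,6R,8E,10S,13S,15S)
Conditions: toluene (2 mM), BHT (cat.), 100 °C
Reagents that add atoms: none
Why: Intramolecular Diels–Alder reaction: the tether fixes the regiochemistry (C13 to C14, C10 to C15) and forces C16 cis to C9, the E,E-diene makes H10 and H13 cis, and the C4/C6 methyl groups select the diene face in the macrocyclic transition state as in the parent abyssomicin series.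

Step 11
Reactants: 22 macrocyclic Diels–Alder adduct (4S,6R,8E,10S,13S,15S)
Product: 23 11,12-epoxide (4S,6R,8E,10S,11S,12R,13S,15S)
Conditions: dimethyldioxirane, acetone, 0 °C
Reagents that add atoms: dimethyldioxirane, CC1(C)OO1
Why: Electrophilic epoxidation of the only electron-rich alkene (C11=C12) from the ring face opposite to C16, C9 and the C13 methyl group; the enone and the tetronate alkene are too electron-poor to react.

Step 12
Reactants: 23 11,12-epoxide (4S,6R,8E,10S,11S,12R,13S,15S)
Product: 25 macrocyclic enone with the C16–O–C12 ether bridge (4S,6R,8E,10S,11S,12S,13S,15S), via demethylated epoxide 24 (not isolated)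
Conditions: LiCl, DMSO, 50 °C; then p-TsOH·H2O, rt
Reagents that add atoms: none
Why: SN2 demethylation of the vinylogous ester by chloride, then acid-promoted 6-endo epoxide opening by the tetronate oxygen at the tertiary C12 with inversion, which closes the oxabicyclo[2.2.2]octane and leaves the C11 hydroxyl trans to the new C12–O bond.

Step 13
Reactants: 25 macrocyclic enone with the C16–O–C12 ether bridge (4S,6R,8E,10S,11S,12S,13S,15S)
Product: 26 Abyssomicin N
Conditions: Mn(dpm)3 (dpm = 2,2,6,6-tetramethylheptane-3,5-dionate; cat.), PhSiH3, i-PrOH–CH2Cl2, argon, rt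
Reagents that add atoms: none
Why: Proposed new method: the trivalent manganese hydride formed from Mn(dpm)3 and PhSiH3 transfers a hydrogen atom to C9 of the strained (8E)-enone, the resulting C8 α-keto radical is held by the 11-membered ring within bonding distance of C16 and closes 5-exo-trig onto the tetronate C2=C16 bond (transannular Giese-type radical conjugate addition), and the C2 radical, stabilised by the lactone and C3 carbonyls, is reduced by divalent manganese to the enolate and protonated by i-PrOH to the enol; C16 becomes R because the C9–C10 tether can reach only the face of C16 over C10, C8 becomes R because the C7 carbonyl must stay on the outer face for the eight-membered ring to close cis-fused, and the closest known reactions are metal-hydride H-atom-transfer reductive radical cyclisations of enones onto electron-poor alkenes and manganese-hydride conjugate reductions.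

**Compound list**
1 | 2,4-dimethylpenta-1,4-diene | C=C(C)CC(C)=C | starting material
2 | 1-(2,3-dimethylbutan-2-yl)-cis-3,5-dimethylborinane | CC(C)C(C)(C)B1C[C@H](C)C[C@H](C)C1 | intermediate
3 | meso-(2R,4S)-2,4-dimethylpentane-1,5-diol | OC[C@H](C)C[C@H](C)CO | intermediate
4 | (3S,5R)-3,5-dimethyltetrahydro-2H-pyran-2-ol (anomer mixture) | C[C@H]1C[C@@H](C)COC1O | intermediate
5 | (3S,5R)-3,5-dimethyltetrahydro-2H-pyran-2-one | C[C@H]1C[C@@H](C)COC1=O | intermediate
6 | 4-methoxyfuran-2(5H)-one (methyl tetronate) | COC1=CC(=O)OC1 | starting material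
7 | 3-lithio-4-methoxyfuran-2(5H)-one | COC1=C([Li])C(=O)OC1 | intermediate
8 | lithium (3S,5R)-2-(4-methoxy-2-oxo-2,5-dihydrofuran-3-yl)-3,5-dimethyltetrahydro-2H-pyran-2-olate (C2 epimers) | C[C@H]1C[C@@H](C)COC1([O-])C2=C(OC)COC2=O.[Li+] | intermediate
9 | 3-[(2S,4R)-5-hydroxy-2,4-dimethylpentanoyl]-4-methoxyfuran-2(5H)-one | COC1=C(C(=O)[C@@H](C)C[C@@H](C)CO)C(=O)OC1 | intermediate
10 | 3-[(2S,4R)-2,4-dimethyl-5-oxopentanoyl]-4-methoxyfuran-2(5H)-one | COC1=C(C(=O)[C@@H](C)C[C@@H](C)C=O)C(=O)OC1 | intermediate
11 | (E)-2-methylbut-2-enal (tiglic aldehyde) | C/C=C(\C)C=O | starting material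
12 | (Z)-1-bromo-2-ethoxyethene | CCO/C=C\Br | starting material
13 | (Z)-2-ethoxyvinyllithium | CCO/C=C\[Li] | intermediate
14 | lithium (1Z,4E)-1-ethoxy-4-methylhexa-1,4-dien-3-olate (racemic) | CCO/C=C\C([O-])/C(C)=C/C.[Li+] | intermediate
15 | (2E,4E)-4-methylhexa-2,4-dienal | C/C=C(C)/C=C/C=O | intermediate
16 | (1E,3E,5E)-1-iodo-5-methylhepta-1,3,5-triene | C/C=C(C)/C=C/C=C/I | intermediate
17 | 3-[(2S,4R,6E,8E,10E)-5-hydroxy-2,4,10-trimethyldodeca-6,8,10-trienoyl]-4-methoxyfuran-2(5H)-one (C5' epimers) | COC1=C(C(=O)[C@@H](C)C[C@@H](C)C(O)/C=C/C=C/C(C)=C/C)C(=O)OC1 | intermediate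
18 | 3-[(2S,4R,6E,8E,10E)-2,4,10-trimethyl-5-oxododeca-6,8,10-trienoyl]-4-methoxyfuran-2(5H)-one | COC1=C(C(=O)[C@@H](C)C[C@@H](C)C(=O)/C=C/C=C/C(C)=C/C)C(=O)OC1 | intermediate
19 | 5-[(dimethylamino)methyl] derivative of 18 (C5 epimers) | CN(C)CC1OC(=O)C(C(=O)[C@@H](C)C[C@@H](C)C(=O)/C=C/C=C/C(C)=C/C)=C1OC | intermediate
20 | 5-[(trimethylammonio)methyl] derivative of 18, iodide | C[N+](C)(C)CC1OC(=O)C(C(=O)[C@@H](C)C[C@@H](C)C(=O)/C=C/C=C/C(C)=C/C)=C1OC.[I-] | intermediate
21 | 4-methoxy-5-methylidene-3-[(2S,4R,6E,8E,10E)-2,4,10-trimethyl-5-oxododeca-6,8,10-trienoyl]furan-2(5H)-one | C=C1OC(=O)C(C(=O)[C@@H](C)C[C@@H](C)C(=O)/C=C/C=C/C(C)=C/C)=C1OC | intermediate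
22 | Diels–Alder adduct (4S,6R,8E,10S,13S,15S): 16-methoxy tetronate spiro-fused at C15 to a cyclohexene (C11=C12, methyls on C12 and C13) and spanned by the 11-membered ring C2–C3(=O)–C4(Me)–C5–C6(Me)–C7(=O)–C8=C9–C10 | C[C@@H]1C[C@H](C)C(=O)C2=C(OC)[C@]3(OC2=O)C[C@H](C)C(C)=C[C@@H]3/C=C/C1=O | intermediate
23 | 11,12-epoxide of 22 (4S,6R,8E,10S,11S,12R,13S,15S), oxygen on the face opposite C16 | C[C@@H]1C[C@H](C)C(=O)C2=C(OC)[C@]3(OC2=O)C[C@H](C)[C@@]4(C)O[C@H]4[C@@H]3/C=C/C1=O | intermediate
24 | 16-O-demethyl-23 (free 3-acyl tetronic acid; lithium salt in the flask in step 12) | C[C@@H]1C[C@H](C)C(=O)C2=C(O)[C@]3(OC2=O)C[C@H](C)[C@@]4(C)O[C@H]4[C@@H]3/C=C/C1=O | intermediate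
25 | macrocyclic (8E)-enone (4S,6R,10S,11S,12S,13S,15S) with oxabicyclo[2.2.2]octane (C16–O–C12), 11-hydroxy, 12- and 13-methyl, tetronate C2=C16 | C[C@@H]1C[C@H](C)C(=O)C2=C3O[C@]4(C)[C@@H](O)[C@H](/C=C/C1=O)[C@]3(C[C@@H]4C)OC2=O | intermediate
26 | Abyssomicin N (4S,6R,8R,10S,11S,12S,13S,15S,16R) | C[C@@H]1C[C@H](C)/C(O)=C2/C(=O)O[C@]34C[C@H](C)[C@]5(C)O[C@]23[C@@H](C[C@H]4[C@@H]5O)C1=O | target

**Step count**
Total steps: 13. Longest linear sequence: 11 steps (steps 1–4 and 7–13).

**Three steps most likely to fail, with fallbacks**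

Step 13 (transannular radical cyclisation). The C8 radical may be reduced before it cyclises, or the wrong C8 epimer may form. The fallback sets out from 25 and comes back at 26 and makes the bond in two polar operations. Hydrogenation of the strained C8=C9 bond (H2, Pd/C, EtOAc; the tetrasubstituted tetronate alkene is inert) gives the 8,9-dihydro macrocycle F1. A thermodynamic base (DBU, MeCN, or t-BuOK, t-BuOH) then forms the C8 enolate of the C7 ketone, which adds across the ring to C16 (transannular Michael addition) under equilibrating conditions that also correct C8, giving 26.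

Step 10 (intramolecular Diels–Alder reaction). The extra C12 methyl group may slow the cycloaddition or erode the facial selectivity. The fallback sets out from 21 and comes back to the route at 24, which closes to 25 under the acid of step 12. Compound 21 is demethylated first (LiCl, DMSO, 50 °C) to the free 3-acyl-5-methylidene tetronic acid F2, whose internally hydrogen-bonded tricarbonyl unit is a stronger and more rigid dienophile. Heating F2 (toluene, 80 °C) gives the macrocyclic tetronic acid F3. Dimethyldioxirane then epoxidises C11=C12 of F3 to give 24.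

Step 3 (single addition of the lithio tetronate to the lactone). Enolisation of the lactone or double addition may compete. The fallback sets out from 5 and comes back at 10. Compound 5 is reduced with i-Bu2AlH (CH2Cl2, −78 °C) to lactol 4. Two equivalents of 7 are added (the first deprotonates the lactol, the second traps its open hydroxy-aldehyde form) to give the diol F4. Both hydroxyl groups are then oxidised with Dess–Martin periodinane, which gives 10 directly and replaces steps 3 and 4.

**Further compounds**
F1 | step 13 | 8,9-dihydro-25 (4S,6R,10S,11S,12S,13S,15S) | C[C@@H]1C[C@H](C)C(=O)C2=C3O[C@]4(C)[C@@H](O)[C@H](CCC1=O)[C@]3(C[C@@H]4C)OC2=O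
F2 | step 10 | 4-hydroxy-5-methylidene-3-[(2S,4R,6E,8E,10E)-2,4,10-trimethyl-5-oxododeca-6,8,10-trienoyl]furan-2(5H)-one | C=C1OC(=O)C(C(=O)[C@@H](C)C[C@@H](C)C(=O)/C=C/C=C/C(C)=C/C)=C1O
F3 | step 10 | 16-O-demethyl-22 (4S,6R,8E,10S,13S,15S) | C[C@@H]1C[C@H](C)C(=O)C2=C(O)[C@]3(OC2=O)C[C@H](C)C(C)=C[C@@H]3/C=C/C1=O
F4 | step 3 | 3-[(2S,4R)-1,5-dihydroxy-2,4-dimethylpentyl]-4-methoxyfuran-2(5H)-one (C1' epimers) | COC1=C(C(O)[C@@H](C)C[C@@H](C)CO)C(=O)OC1
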